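If you lower the charge from 0.500 M to 0.200 M and leave the catalyst at 0.00100 M, decide first whether the amber well can keep the 6.5 min clock or needs a longer one. Blue had turned 46.7% of its charge by then, so take that share as the mark.

| flask | starting material | catalyst | target | time |
|---|---|---|---|---|
| blue | 0.500 M | 0.00100 M |  |  |
| ochre | 0.500 M | 0.00150 M |  |  |
| green | 0.750 M | 0.00100 M |  |  |
| violet | 0.500 M | 0.00100 M | 0.250 M |  |
| amber | 0.200 M | 0.00100 M |  | 6.5 min |

| run | time / min | [target] / M |
|---|---|---|
| blue run | 1.1 | 0.0664 |
| blue run | 2.2 | 0.1151 |
| blue run | 3.2 | 0.1537 |
| blue run | 4.3 | 0.1848 |
| blue run | 5.4 | 0.2175 |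
| blue run | 6.5 | 0.2334 |
| ochre run | 1.1 | 0.0940 |
| ochre run | 2.2 | 0.1523 |
| ochre run | 3.2 | 0.1995 |
| ochre run | 4.3 | 0.2378 |
| ochre run | 5.4 | 0.2636 |
| ochre run | 6.5 | 0.2937 |
| green run | 1.1 | 0.0949 |
| green run | 2.2 | 0.1647 |
| green run | 3.2 | 0.2068 |
| green run | 4.3 | 0.2529 |
| green run | 5.4 | 0.2914 |
| green run | 6.5 | 0.3247 |
| violet run | 1.1 | 0.2901 |
| violet run | 2.2 | 0.3218 |
| violet run | 3.2 | 0.3483 |
| violet run | 4.3 | 0.3724 |
| violet run | 5.4 | 0.3971 |
| violet run | 6.5 | 0.4219 |

(readings scatter by 0.002 M)

1. reaction order in [catalyst] at the outset, round the charge of the blue run, defined at two percent of the starting material turned into target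
2. reaction order in [starting material] at the outset, round the charge of the blue run, defined at two percent of the starting material turned into target (one fixed amount of target, the same in the runs compared)
3. target in the amber run at 6.5 min, as a share of the starting material charged

- Overall: starting material -> target, with catalyst as catalyst.
- Constant volume, constant temperature.
- A reading of a species includes what of it is bound.
- An order is taken over about fifteen percent of the charge, up and down.

Read the runs as decays. Green, charged 1.50 times as high as blue, held 1.43 times blue's target at the first reading, so treat the share turned per minute as nearly free of the charge. Violet, which starts with target equal to 50.0% of its charge, gained 8.02% of its charge by the first reading, less than the 13.3% of blue. So the slowing goes with the target present, and the share turned per minute should follow the target in the flask.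

Now take one quantity from blue. By 2.2 min blue had turned 23.0% of its charge, which gives 8.41 min. Call this the mean lifetime up to a given target: the time elapsed divided by the natural log of the charge over what remains, as for a pseudo-first-order decay. Divide the amber clock by it to count 0.773 lifetimes, so amber turns 53.8% of its charge. That is 21.5% of blue's charge, close to the stretch of blue where the lifetime was read. It beats the mark, so leave the clock and the catalyst alone.

The forecast gave orders of 0.97 in catalyst and 0.95 in starting material, and 55% for amber, reasoning “so the target inhibits”. The figure reckoned here sits slightly lower.

The flask gives orders of 1.0 and 1.0, and 54.3% in amber.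

    catalyst + starting material → target + catalyst (150.6 M⁻¹ min⁻¹)
    catalyst + target ⇌ catalyst-product complex, settled at all times (4.070 M⁻¹)

Amber's own mean lifetime, taken from its 54.3%, is 8.29 min, longer than the 6.64 min that its catalyst charge gives with none of it bound, because in amber target joins catalyst as the catalyst-product complex. With that joining taken away, amber turns 62.4% instead of 54.3%. Count green the same way: blue's lifetime, 8.41 min at 2.2 min, had grown by 4.3 min to 9.32 min, up to nearly the target of a quarter of green's charge; that puts this quarter at 2.68 min, and green took 2.67 min.

The data are calculated for an exercise; scatter was added.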